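## Structural features

The target is a (3R)-isoflavan. Ring A is fused to the dihydropyran ring C through C4a–C8a, C3 carries aryl ring B, and ring B is fused through C2'–O and C3'–C to a 2,2-dimethyl-2H-pyran (ring D), leaving 4'-OH free. Ring A is a phloroglucinol-type arene with five substituents and one hydrogen (C4a alkyl, C5 OMe, C6 prenyl, C7 OH, C8 H, C8a O1), so it is pentasubstituted and must not be counted as hexasubstituted. C3 is the only stereocentre; it lies between two methylene groups (C2 and C4), has no stereogenic neighbour, and its hydrogen is only weakly acidic, so it can be set early and carried through strong base. The fragile groups are the prenyl chain ortho to a free phenol (acid closes it to a chroman), the styrene-like double bond of ring D (acid, hydrogenation, oxidants) and the electron-rich phenols (oxidation). The real difficulty is the regiochemistry of ring A: three oxygens must be told apart and the prenyl group must sit at C6 and not at C8, which electrophilic substitution of a phloroglucinol cannot secure. The key step exploits the alternating pattern of ring A: C7(OH)–C6(prenyl)–C5(OMe) is the imprint of a ketene carbonyl joined to the two carbons of an ynol ether, and C4a(alkyl)–C8a(O)–C8(H) is the imprint of C2–C3–C4 of a 3-siloxycyclobutenone. Design change to the precursor: the ring B phenol is carried as a triisopropylsilyl ether like the other two oxygens that must be freed, so one fluoride treatment replaces a final acid deprotection next to the prenyl group and ring D.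

## Logic of the disconnections

31 to 29. The O1–C2 bond is cut. An aryl alkyl ether made by 6-exo closure of a phenol onto a primary carbinol is the safest bond of ring C to form last, because C3 is not involved and no acid is needed. The gain is an open chain on a free resorcinol. The forward step must activate one primary hydroxyl in the presence of three phenols; only the C8a oxygen can reach C2.

29 to 28. Three O–Si bonds are cut (at C8a–O, C2–O and C4'–O). With silicon on all three oxygens one fluoride operation is enough and no acid step follows the introduction of the prenyl group. The forward step needs a buffered fluoride source so that the phenoxides are not oxidised.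

28 to 19 and 23. C4a–C5 and C6–C7 are cut. The C7–C8 bond is not new: it is the C1–C4 bond of the four-membered ring of 19, broken and re-formed during the step, while the bond that corresponds to C7–C4a in 19 is the one sacrificed. This removes ring A with all five substituents and leaves two pieces whose substitution is set by simple polar chemistry. The forward step needs heat, a partner that beats the two alkenes for the ketene, and silyl groups that survive about 110 °C.

19 to 18. The two bonds of the four-membered ring that correspond to C7–C4a and C8–C8a are cut, leaving 18 and a two-carbon cumulene introduced as a gas in step 8. The same polarity that steers the key step steers this [2+2] cycloaddition. The gain is an open-chain alkyne. The forward step demands anhydrous handling, because the enol silyl ether of 19 behaves as a vinylogous silyl ester.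

18 to 15. The inserted carbon C4a is removed: the C4–C4a bond, the C4a–C8a triple bond and the enol O–Si bond are cut. This traces the oxygenated alkyne to an ordinary ester carbonyl, the future C8a. The forward step uses strong bases, so every protecting group is a silyl ether, and a bulky silyl chloride is needed for O- rather than C-silylation.

15 to 12. The ester O–CH3 bond and the O–Si bond at C2 are cut and the acyl–oxygen bond of the five-membered ring is restored. The gain is a compact cyclic precursor that already holds C2, C3, C4 and the future C8a. The forward step must open the ring without loss of the aryl silyl ether and trap the open form before it closes again.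

12 to 10 and 11. The C3–C1' bond is cut. It is the one bond at the stereocentre that a catalytic enantioselective conjugate addition to a commercial acceptor can make. The forward step demands that an ortho-alkoxy, electron-rich boronic acid transmetalates faster than it protodeboronates, and that the ligand controls the face.

10 to 7, 4, 2 and 1. The C–B bond is cut (10 to 7), then the C3'–C bond and the O–CMe2 bond of ring D (7 to 4), then the aryl O–C bond (4 to 2 and 3) and an O–Si bond (2 to 1). Ring D is built first on a cheap bromophenol because bromine blocks one ortho position and leaves a single site for the rearrangement. The forward sequence demands mono-silylation of 1 at the less hindered hydroxyl.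

23 to 20 and 21. The bond between the alkyne carbon and the allylic CH2 is cut and the triple bond is traced to 20 by double elimination. Two commercial liquids give 23 in one operation. The forward step must avoid excess amide base, which would isomerise the skipped enyne.

## Other disconnections considered

Alternative 1: The cut is C3–C4 together with O1–C2 (as an acyl–oxygen bond).
- Forward step: base releases the quinone methide A3 from sulfone A2. Acid A4, activated in situ and enolised on a chiral isothiourea, adds through its α-carbon to the methylene of A3, and the phenoxide lactonises to give A1 and free the catalyst.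
- In favour: ring C and C3 arise in one catalytic, enantioselective, convergent step; A2 is symmetrical; no organolithium homologation and no gaseous reagent are needed. In convergence and in steps to the isoflavan skeleton it is better than the chosen plan, and in catalyst control of C3 it is its equal.
- Against: A1 carries neither the C5 methyl ether nor the C6 prenyl group. O-methylation is simple, but prenylation must then choose C6 over C8, which is exactly the problem of ring A, only postponed. C2 is at the carboxyl level and needs two or three steps to reach CH2. C3 of A1 is α to an aryl ester and benzylic, so base-mediated racemisation threatens, whereas C3 in the chosen route is never acidic. A3 has an unsubstituted methylene terminus and should oligomerise easily. The methoxymethyl ethers need acid at the end.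
- Comparison: both plans place substituents by polarity, but only the chosen plan fixes the ring A pattern by construction. The alternative should not be shorter overall once ring A is completed.

Alternative 2: The cut is C3–C1' and C4–C4a.
- Forward step: aryllithium A7 adds to vinylboronate A8. The aryl palladium species formed from triflate A6 and zerovalent palladium (Pd(OAc)2, chiral bisphosphine) binds the vinyl group and induces a 1,2-shift of the ring B aryl from boron to carbon, which sets C3. Reductive elimination forms C4–C4a and gives A5.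
- In favour: three components join in one enantioselective step, and boron remains as a handle for C2 (Matteson homologation, then oxidation, both stereoretentive). In convergence it is better than the chosen plan; in catalyst control of C3 it is equal.
- Against: A6 is the complete pentasubstituted ring A, which must be made separately with the prenyl group at C6, so the regiochemical problem is moved, not solved. Its triflate is electron-rich and flanked by two ortho oxygens, which should slow oxidative addition and reductive elimination. The migrating aryl is ortho-substituted, and the prenyl and ring D alkenes can bind the cationic divalent palladium. All oxygens are methoxymethyl ethers, so acid is needed after the prenyl group and ring D are present.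
- Comparison: after A5 about four steps remain (homologation, oxidation, deprotection, ring closure) against two after the chosen key step.

Alternative 3: The cut is the C3'–C bond and the O–CMe2 bond of ring D, made last.
- Forward step: heating A10 should trigger aromatic Claisen rearrangement to C3' (the only free ortho position), [1,5]-hydrogen shift and oxa-6π electrocyclisation to give A9.
- In favour: regiochemistry is unambiguous and no reagent is needed. In mechanism and regiocontrol it is the equal of step 3 of the chosen route, which runs the same cascade. It is better in one respect: ring B would pass through the asymmetric C–C bond formation as a simple resorcinol derivative, less hindered than 10, and ring D would be exposed to fewer steps.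
- Against: it is a late-stage tactic and says nothing about ring A or C3, since A10 presupposes the whole isoflavan. It needs 2'-OH distinguished from 4'-OH and a tertiary propargyl ether installed late on a hindered phenol. The fully elaborated compound would be heated to about 150–180 °C, and A9 still needs acid to remove two methoxymethyl groups.
- Comparison: it could be grafted onto the chosen route at the cost of about two late steps; it is not adopted because step 3 does the same on a simple bromophenol.

Key step: step 10

Remarks on the chemistry.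
- The sense of induction in step 5 is assigned from the facial model established for rhodium/BINAP additions to cyclic enones and unsaturated lactones; the antipodal ligand would be used if the assignment proved opposite.
- Ketene for step 8 is generated from acetone by pyrolysis and passed in as a gas.
- Abbreviations: TIPS = triisopropylsilyl; TBS = tert-butyldimethylsilyl; ArT = 2,2-dimethyl-5-(triisopropylsilyloxy)-2H-chromen-8-yl (ring B with ring D, bonded through chromene C8 = C1').

## Route

Step 1
Reactants: 1 4-bromoresorcinol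
Product: 2 2-bromo-5-(triisopropylsilyloxy)phenol
Conditions: TIPSCl (1.05 equiv), imidazole, CH2Cl2, 0 °C
Reagents that add atoms: chlorotriisopropylsilane, CC(C)[Si](Cl)(C(C)C)C(C)C
Why: Silylation with a bulky silyl chloride under imidazole is sterically controlled; the hydroxyl para to bromine is open whereas the one ortho to bromine is shielded, so mono-silylation at the former should dominate.

Step 2
Reactants: 2 2-bromo-5-(triisopropylsilyloxy)phenol; 3 3-chloro-3-methylbut-1-yne
Product: 4 [4-bromo-3-(2-methylbut-3-yn-2-yloxy)phenoxy]triisopropylsilane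
Conditions: DBU, CuCl2·2H2O (1 mol %), MeCN, 0 °C to rt
Reagents that add atoms: none
Why: Copper-catalysed propargylic etherification of phenols with tertiary propargyl chlorides is the standard entry to aryl 1,1-dimethylpropargyl ethers; the remaining phenol is acidic (ortho bromine) and DBU leaves the aryl silyl ether intact.

Step 3
Reactants: 4 [4-bromo-3-(2-methylbut-3-yn-2-yloxy)phenoxy]triisopropylsilane
Product: 7 8-bromo-2,2-dimethyl-5-(triisopropylsilyloxy)-2H-chromene, via allenylphenol 5 (not isolated), via ortho-quinone methide 6 (not isolated)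
Conditions: PhNEt2, 185 °C
Reagents that add atoms: none
Why: Aromatic propargyl Claisen rearrangement and tautomerisation give 5, a [1,5]-hydrogen shift gives 6 and oxa-6π electrocyclisation closes ring D; bromine blocks one ortho position, so only the carbon between the two oxygens can accept the side chain, which fixes the 8-bromo-5-silyloxy pattern.

Step 4
Reactants: 7 8-bromo-2,2-dimethyl-5-(triisopropylsilyloxy)-2H-chromene
Product: 10 ArT-boronic acid, via aryllithium 8 (not isolated), via lithium triisopropoxyborate 9 (not isolated)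
Conditions: n-BuLi, THF, −78 °C; B(Oi-Pr)3, −78 °C to rt; 1 M HCl to pH 5, 0 °C
Reagents that add atoms: triisopropyl borate, CC(C)OB(OC(C)C)OC(C)C; water, O
Why: Bromine–lithium exchange at −78 °C is faster than any deprotonation and the aryllithium is stabilised by the adjacent ring oxygen; borate trapping and mild hydrolysis is the standard arylboronic acid synthesis.

Step 5
Reactants: 10 ArT-boronic acid; 11 furan-2(5H)-one
Product: 12 (4R)-4-ArT-dihydrofuran-2(3H)-one
Conditions: [RhCl(C2H4)2]2 (2.5 mol %), (R)-BINAP (5.5 mol %), aq. KOH (10 mol %), 1,4-dioxane/H2O, 40 °C; 10 (2 equiv)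
Reagents that add atoms: none
Why: Hayashi–Miyaura asymmetric conjugate addition: transmetalation gives an aryl complex of monovalent rhodium, the butenolide C=C inserts with enantioface selection by the BINAP ligand, and water releases the product; by the facial model for cyclic enones and lactones the (R)-ligand should give 4R, the only stereocentre of the route.

Step 6
Reactants: 12 (4R)-4-ArT-dihydrofuran-2(3H)-one
Product: 15 methyl (3R)-4-(tert-butyldimethylsilyloxy)-3-ArT-butanoate, via lithium carboxylate 13 (not isolated), via hydroxy ester 14 (not isolated)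
Conditions: LiOH·H2O (1.05 equiv), THF/H2O, 0 °C; evaporate, toluene azeotrope; MeI, DMF, 0 °C to rt; then imidazole, TBSCl, rt
Reagents that add atoms: lithium hydroxide, [Li+].[OH-]; iodomethane, CI; tert-butyldimethylsilyl chloride, CC(C)(C)[Si](C)(C)Cl
Why: Saponification, SN2 O-methylation of the carboxylate in DMF and immediate silylation of the primary alcohol trap the open form before it can relactonise; none of these operations touches C3.

Step 7
Reactants: 15 methyl (3R)-4-(tert-butyldimethylsilyloxy)-3-ArT-butanoate
Product: 18 tert-butyldimethyl{[(2R)-2-ArT-5-(triisopropylsilyloxy)pent-4-yn-1-yl]oxy}silane, via dibromo enolate 16 (not isolated), via lithium ynolate 17 (not isolated)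
Conditions: CH2Br2, lithium 2,2,6,6-tetramethylpiperidide, THF, −78 °C; add 15; LiN(SiMe3)2, −78 °C; n-BuLi, −78 to 0 °C; TIPSCl, −78 °C to rt
Reagents that add atoms: dibromomethane, BrCBr; chlorotriisopropylsilane, CC(C)[Si](Cl)(C(C)C)C(C)C
Why: Kowalski ester homologation: acylation of LiCHBr2, enolisation to 16, bromine–lithium exchange and 1,2-shift of the alkyl group to the carbenoid carbon give ynolate 17, which the bulky TIPSCl silylates on oxygen; the migrating carbon is a CH2, so C3 is unaffected.

Step 8
Reactants: 18 tert-butyldimethyl{[(2R)-2-ArT-5-(triisopropylsilyloxy)pent-4-yn-1-yl]oxy}silane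
Product: 19 2-[(2R)-3-(tert-butyldimethylsilyloxy)-2-ArT-propyl]-3-(triisopropylsilyloxy)cyclobut-2-en-1-one
Conditions: ketene (gas, from pyrolysis of acetone), CH2Cl2, −20 to 0 °C; concentrate, use crude
Reagents that add atoms: ketene, C=C=O
Why: Thermal [2+2] cycloaddition of ketene with a siloxyalkyne, a known reaction of triisopropylsiloxyalkynes; the electrophilic ketene carbonyl carbon bonds to the nucleophilic alkyl-bearing alkyne carbon, which gives only the 2-alkyl-3-siloxy regioisomer.

Step 9
Reactants: 20 chloroacetaldehyde dimethyl acetal; 21 prenyl bromide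
Product: 23 1-methoxy-5-methylhex-4-en-1-yne, via sodium methoxyethynide 22 (not isolated)
Conditions: NaNH2 (3.0 equiv), liquid NH3, −33 °C; then 21, −40 to −33 °C; pentane extraction, distillation
Reagents that add atoms: none
Why: Double elimination (HCl, then MeOH) from the chloroacetal by NaNH2 is the standard route to alkoxyacetylides, and SN2 alkylation with the primary allylic bromide installs the prenyl group; a methyl ynol ether is chosen because it cannot fragment by a retro-ene path at the temperature of step 10.

Step 10
Reactants: 19 2-[(2R)-3-(tert-butyldimethylsilyloxy)-2-ArT-propyl]-3-(triisopropylsilyloxy)cyclobut-2-en-1-one; 23 1-methoxy-5-methylhex-4-en-1-yne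
Product: 28 4-[(2R)-3-(tert-butyldimethylsilyloxy)-2-ArT-propyl]-3-methoxy-2-(3-methylbut-2-en-1-yl)-5-(triisopropylsilyloxy)phenol, via siloxy vinylketene 24 (not isolated), via vinylcyclobutenone 25 (not isolated), via dienylketene 26 (not isolated), via cyclohexadienone 27 (not isolated)
Conditions: 23 (2 equiv), toluene (0.3 M, degassed), sealed tube, 80 °C then 110 °C
Reagents that add atoms: none
Why: Heating opens 19 by conrotatory 4π electrocyclic ring opening to vinylketene 24, whose electrophilic ketene carbon bonds to the nucleophilic prenyl-bearing carbon of 23 while its α-carbon bonds to the methoxy-bearing carbon in a regiospecific [2+2] cycloaddition giving 25. A second 4π opening gives dienylketene 26, which closes ring A by thermal disrotatory 6π electrocyclisation (re-forming the C7–C8 bond) to 27, and tautomerisation gives phenol 28. This is the Danheiser benzannulation, whose closest known cases are the reactions of 3-alkoxy- and 3-siloxycyclobutenones and of other cyclobutenones with alkoxy- and siloxyalkynes. The net result is two new ring bonds, C4a–C5 and C6–C7, and loss of the old C7–C4a bond; no stereocentre is created, the quaternary centre of 25 is destroyed again, and C3 lies in the side chain and cannot be touched. The step needs regioselectivity, secured by the polarity match of ketene carbonyl carbon and ynol ether β-carbon (ketene oxygen becomes C7–OH, prenyl C6, methoxy C5, the silyloxy carbon C8a, the ring CH2 C8), and chemoselectivity, which rests on the ynol ether being a far better ketenophile than the prenyl alkene or the ring D double bond. An excess of 23 keeps the vinylketene from acylating the product phenol, and the donor at C3 slows the first ring opening, which is why the temperature is raised in two stages.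

Step 11
Reactants: 28 4-[(2R)-3-(tert-butyldimethylsilyloxy)-2-ArT-propyl]-3-methoxy-2-(3-methylbut-2-en-1-yl)-5-(triisopropylsilyloxy)phenol
Product: 29 4-[(2R)-3-hydroxy-2-(5-hydroxy-2,2-dimethyl-2H-chromen-8-yl)propyl]-5-methoxy-6-(3-methylbut-2-en-1-yl)benzene-1,3-diol
Conditions: Bu4NF (4 equiv), AcOH (4 equiv), THF, 0 °C to rt, argon
Reagents that add atoms: none
Why: Fluoride cleaves the two aryl silyl ethers and the primary alkyl silyl ether by attack at silicon; acetic acid buffers the phenoxides so the electron-rich ring is not oxidised, and neither the prenyl group nor ring D meets strong acid or base.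

Step 12
Reactants: 29 4-[(2R)-3-hydroxy-2-(5-hydroxy-2,2-dimethyl-2H-chromen-8-yl)propyl]-5-methoxy-6-(3-methylbut-2-en-1-yl)benzene-1,3-diol
Product: 31 (3R)-3-(5-hydroxy-2,2-dimethyl-2H-chromen-8-yl)-5-methoxy-6-(3-methylbut-2-en-1-yl)-3,4-dihydro-2H-chromen-7-ol, via oxyphosphonium phenoxide 30 (not isolated)
Conditions: PPh3, DIAD, THF (0.01 M), 0 °C to rt
Reagents that add atoms: none
Why: Intramolecular Mitsunobu etherification: the primary alcohol is activated as oxyphosphonium 30 and displaced by the C8a phenoxide in a 6-exo-tet closure, the only ring size open to any of the three phenols; substitution occurs at CH2, so C3 keeps its configuration.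

## Compound list

1 | 4-bromoresorcinol | Oc1ccc(Br)c(O)c1 | starting material
2 | 2-bromo-5-(triisopropylsilyloxy)phenol | Oc1cc(O[Si](C(C)C)(C(C)C)C(C)C)ccc1Br | intermediate
3 | 3-chloro-3-methylbut-1-yne | C#CC(C)(C)Cl | starting material
4 | [4-bromo-3-(2-methylbut-3-yn-2-yloxy)phenoxy]triisopropylsilane | C#CC(C)(C)Oc1cc(O[Si](C(C)C)(C(C)C)C(C)C)ccc1Br | intermediate
5 | 6-bromo-2-(3-methylbuta-1,2-dien-1-yl)-3-(triisopropylsilyloxy)phenol | CC(C)=C=Cc1c(O)c(Br)ccc1O[Si](C(C)C)(C(C)C)C(C)C | intermediate (not isolated)
6 | 2-bromo-6-(3-methylbut-2-en-1-ylidene)-5-(triisopropylsilyloxy)cyclohexa-2,4-dien-1-one | CC(C)=CC=C1C(=O)C(Br)=CC=C1O[Si](C(C)C)(C(C)C)C(C)C | intermediate (not isolated)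
7 | 8-bromo-2,2-dimethyl-5-(triisopropylsilyloxy)-2H-chromene | CC1(C)C=Cc2c(O[Si](C(C)C)(C(C)C)C(C)C)ccc(Br)c2O1 | intermediate
8 | [2,2-dimethyl-5-(triisopropylsilyloxy)-2H-chromen-8-yl]lithium | [Li]c1ccc(O[Si](C(C)C)(C(C)C)C(C)C)c2C=CC(C)(C)Oc12 | intermediate (not isolated)
9 | lithium [2,2-dimethyl-5-(triisopropylsilyloxy)-2H-chromen-8-yl]tri(propan-2-yloxy)borate | [Li+].CC(C)O[B-](OC(C)C)(OC(C)C)c1ccc(O[Si](C(C)C)(C(C)C)C(C)C)c2C=CC(C)(C)Oc12 | intermediate (not isolated)
10 | [2,2-dimethyl-5-(triisopropylsilyloxy)-2H-chromen-8-yl]boronic acid | OB(O)c1ccc(O[Si](C(C)C)(C(C)C)C(C)C)c2C=CC(C)(C)Oc12 | intermediate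
11 | furan-2(5H)-one | O=C1OCC=C1 | starting material
12 | (4R)-4-[2,2-dimethyl-5-(triisopropylsilyloxy)-2H-chromen-8-yl]dihydrofuran-2(3H)-one | O=C1C[C@H](c2ccc(O[Si](C(C)C)(C(C)C)C(C)C)c3c2OC(C)(C)C=C3)CO1 | intermediate
13 | lithium (3R)-4-hydroxy-3-[2,2-dimethyl-5-(triisopropylsilyloxy)-2H-chromen-8-yl]butanoate | [Li+].[O-]C(=O)C[C@H](c1ccc(O[Si](C(C)C)(C(C)C)C(C)C)c2c1OC(C)(C)C=C2)CO | intermediate (not isolated)
14 | methyl (3R)-4-hydroxy-3-[2,2-dimethyl-5-(triisopropylsilyloxy)-2H-chromen-8-yl]butanoate | COC(=O)C[C@H](c1ccc(O[Si](C(C)C)(C(C)C)C(C)C)c2c1OC(C)(C)C=C2)CO | intermediate (not isolated)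
15 | methyl (3R)-4-(tert-butyldimethylsilyloxy)-3-[2,2-dimethyl-5-(triisopropylsilyloxy)-2H-chromen-8-yl]butanoate | COC(=O)C[C@H](c1ccc(O[Si](C(C)C)(C(C)C)C(C)C)c2c1OC(C)(C)C=C2)CO[Si](C)(C)C(C)(C)C | intermediate
16 | lithium (4R)-1,1-dibromo-5-(tert-butyldimethylsilyloxy)-4-[2,2-dimethyl-5-(triisopropylsilyloxy)-2H-chromen-8-yl]pent-1-en-2-olate | [Li+].[O-]C(=C(Br)Br)C[C@H](c1ccc(O[Si](C(C)C)(C(C)C)C(C)C)c2c1OC(C)(C)C=C2)CO[Si](C)(C)C(C)(C)C | intermediate (not isolated)
17 | lithium (4R)-5-(tert-butyldimethylsilyloxy)-4-[2,2-dimethyl-5-(triisopropylsilyloxy)-2H-chromen-8-yl]pent-1-yn-1-olate | [Li+].[O-]C#CC[C@H](c1ccc(O[Si](C(C)C)(C(C)C)C(C)C)c2c1OC(C)(C)C=C2)CO[Si](C)(C)C(C)(C)C | intermediate (not isolated)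
18 | tert-butyldimethyl{[(2R)-2-[2,2-dimethyl-5-(triisopropylsilyloxy)-2H-chromen-8-yl]-5-(triisopropylsilyloxy)pent-4-yn-1-yl]oxy}silane | CC(C)[Si](C(C)C)(C(C)C)OC#CC[C@H](c1ccc(O[Si](C(C)C)(C(C)C)C(C)C)c2c1OC(C)(C)C=C2)CO[Si](C)(C)C(C)(C)C | intermediate
19 | 2-[(2R)-3-(tert-butyldimethylsilyloxy)-2-[2,2-dimethyl-5-(triisopropylsilyloxy)-2H-chromen-8-yl]propyl]-3-(triisopropylsilyloxy)cyclobut-2-en-1-one | O=C1CC(O[Si](C(C)C)(C(C)C)C(C)C)=C1C[C@H](c1ccc(O[Si](C(C)C)(C(C)C)C(C)C)c2c1OC(C)(C)C=C2)CO[Si](C)(C)C(C)(C)C | intermediate
20 | chloroacetaldehyde dimethyl acetal (2-chloro-1,1-dimethoxyethane) | COC(CCl)OC | starting material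
21 | prenyl bromide (1-bromo-3-methylbut-2-ene) | CC(C)=CCBr | starting material
22 | sodium methoxyethynide | [Na+].[C-]#COC | intermediate (not isolated)
23 | 1-methoxy-5-methylhex-4-en-1-yne | COC#CCC=C(C)C | intermediate
24 | 2-[(2R)-3-(tert-butyldimethylsilyloxy)-2-ArT-propyl]-3-(triisopropylsilyloxy)buta-1,3-dien-1-one | O=C=C(C[C@H](c1ccc(O[Si](C(C)C)(C(C)C)C(C)C)c2c1OC(C)(C)C=C2)CO[Si](C)(C)C(C)(C)C)C(=C)O[Si](C(C)C)(C(C)C)C(C)C | intermediate (not isolated)
25 | 4-[(2R)-3-(tert-butyldimethylsilyloxy)-2-ArT-propyl]-3-methoxy-2-(3-methylbut-2-en-1-yl)-4-[1-(triisopropylsilyloxy)ethenyl]cyclobut-2-en-1-one (both C4 epimers) | O=C1C(CC=C(C)C)=C(OC)C1(C[C@H](c1ccc(O[Si](C(C)C)(C(C)C)C(C)C)c2c1OC(C)(C)C=C2)CO[Si](C)(C)C(C)(C)C)C(=C)O[Si](C(C)C)(C(C)C)C(C)C | intermediate (not isolated)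
26 | 4-[(2R)-3-(tert-butyldimethylsilyloxy)-2-ArT-propyl]-3-methoxy-2-(3-methylbut-2-en-1-yl)-5-(triisopropylsilyloxy)hexa-1,3,5-trien-1-one | O=C=C(CC=C(C)C)C(OC)=C(C[C@H](c1ccc(O[Si](C(C)C)(C(C)C)C(C)C)c2c1OC(C)(C)C=C2)CO[Si](C)(C)C(C)(C)C)C(=C)O[Si](C(C)C)(C(C)C)C(C)C | intermediate (not isolated)
27 | 4-[(2R)-3-(tert-butyldimethylsilyloxy)-2-ArT-propyl]-3-methoxy-2-(3-methylbut-2-en-1-yl)-5-(triisopropylsilyloxy)cyclohexa-2,4-dien-1-one | O=C1CC(O[Si](C(C)C)(C(C)C)C(C)C)=C(C[C@H](c2ccc(O[Si](C(C)C)(C(C)C)C(C)C)c3c2OC(C)(C)C=C3)CO[Si](C)(C)C(C)(C)C)C(OC)=C1CC=C(C)C | intermediate (not isolated)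
28 | 4-[(2R)-3-(tert-butyldimethylsilyloxy)-2-ArT-propyl]-3-methoxy-2-(3-methylbut-2-en-1-yl)-5-(triisopropylsilyloxy)phenol | COc1c(CC=C(C)C)c(O)cc(O[Si](C(C)C)(C(C)C)C(C)C)c1C[C@H](c1ccc(O[Si](C(C)C)(C(C)C)C(C)C)c2c1OC(C)(C)C=C2)CO[Si](C)(C)C(C)(C)C | intermediate
29 | 4-[(2R)-3-hydroxy-2-(5-hydroxy-2,2-dimethyl-2H-chromen-8-yl)propyl]-5-methoxy-6-(3-methylbut-2-en-1-yl)benzene-1,3-diol | COc1c(CC=C(C)C)c(O)cc(O)c1C[C@H](c1ccc(O)c2c1OC(C)(C)C=C2)CO | intermediate
30 | {(2R)-3-[2,4-dihydroxy-6-methoxy-5-(3-methylbut-2-en-1-yl)phenyl]-2-(5-hydroxy-2,2-dimethyl-2H-chromen-8-yl)propoxy}triphenylphosphonium, C8a phenoxide zwitterion | COc1c(CC=C(C)C)c(O)cc([O-])c1C[C@H](c1ccc(O)c2c1OC(C)(C)C=C2)CO[P+](c1ccccc1)(c1ccccc1)c1ccccc1 | intermediate (not isolated)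
31 | (3R)-3-(5-hydroxy-2,2-dimethyl-2H-chromen-8-yl)-5-methoxy-6-(3-methylbut-2-en-1-yl)-3,4-dihydro-2H-chromen-7-ol | COc1c(CC=C(C)C)c(O)cc2c1C[C@H](c1ccc(O)c3c1OC(C)(C)C=C3)CO2 | target

## Step count and least certain steps

Total: 12 steps. Longest linear sequence: 11 steps (steps 1–8, 10, 11, 12); step 9 is a one-step branch.

**Step 10 (key step).**
- Risk: slow first ring opening, because the donor at C3 stabilises the cyclobutenone; loss of the enol silyl group through adventitious proton sources; and acylation of the product phenol by unreacted vinylketene.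
- Fallback (from 19, back at 31): close O1–C2 before ring A is built.
  - HF·pyridine in THF should remove the enol and primary alkyl silyl groups of 19 and give 3-hydroxy-2-[(2R)-3-hydroxy-2-ArT-propyl]cyclobut-2-en-1-one F1.
  - Intramolecular Mitsunobu O-alkylation of this vinylogous acid (PPh3, DIAD) should give the bicyclic enol ether (4R)-4-ArT-2-oxabicyclo[4.2.0]oct-1(6)-en-7-one F2, a 3-alkoxycyclobutenone that cannot lose its oxygen substituent.
  - Heating F2 with 23 as in step 10 should give the ring B silyl ether of the target, (3R)-3-ArT-5-methoxy-6-(3-methylbut-2-en-1-yl)-3,4-dihydro-2H-chromen-7-ol F3, and Bu4NF/AcOH should release 31.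
  - This still relies on the pericyclic cascade, so it answers loss of the silyl group but not an intrinsically unreactive vinylketene.

**Step 7.**
- Risk: incomplete carbenoid rearrangement, competing C-silylation of the ynolate, and attack of excess alkyllithium on the aryl silyl ether.
- Fallback (from 12, back at 17 and then 18): form the ynolate by oxidation of an acetylide instead of by carbenoid rearrangement.
  - i-Bu2AlH should reduce 12 to the lactol (4R)-4-ArT-tetrahydrofuran-2-ol F4.
  - Seyferth–Gilbert homologation in its Ohira–Bestmann form (dimethyl (1-diazo-2-oxopropyl)phosphonate, K2CO3, MeOH) should give (2R)-2-ArT-pent-4-yn-1-ol F5.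
  - TBSCl/imidazole should give tert-butyldimethyl{[(2R)-2-ArT-pent-4-yn-1-yl]oxy}silane F6.
  - Deprotonation with LiN(SiMe3)2 and oxidation of the lithium acetylide with t-BuOOLi should give ynolate 17, which TIPSCl converts into 18.

**Step 5.**
- Risk: protodeboronation of the electron-rich ortho-alkoxy boronic acid outrunning transmetalation, and erosion of enantioface selection with the hindered aryl group.
- Fallback (from 7, back at 15, bypassing steps 4–6): auxiliary-controlled cuprate addition.
  - Bromine–lithium exchange of 7, transmetalation with MgBr2·OEt2 and CuBr·SMe2-mediated conjugate addition to (4S)-3-[(2E)-4-(tert-butyldimethylsilyloxy)but-2-enoyl]-4-phenyl-1,3-oxazolidin-2-one F7.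
  - F7 would come from a Horner–Wadsworth–Emmons reaction of (tert-butyldimethylsilyloxy)acetaldehyde with the diethylphosphonoacetyl derivative of (S)-4-phenyloxazolidin-2-one.
  - The chelated s-cis imide exposes the face opposite the phenyl group, which is predicted to give (4S)-3-[(3R)-4-(tert-butyldimethylsilyloxy)-3-ArT-butanoyl]-4-phenyl-1,3-oxazolidin-2-one F8.
  - MeOMgBr (from MeMgBr and MeOH) should transesterify F8 to 15 and release the auxiliary.

**Step 6.**
- Risk: cleavage of the aryl silyl ether by hydroxide, and relactonisation of the hydroxy ester before silylation.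
- Fallback (from 12, back at 16 and then 18): hydroxide-free opening.
  - Me2AlCl/MeONHMe·HCl should open 12 to (3R)-4-hydroxy-N-methoxy-N-methyl-3-ArT-butanamide F9, which does not relactonise readily.
  - TBSCl/imidazole should give (3R)-4-(tert-butyldimethylsilyloxy)-N-methoxy-N-methyl-3-ArT-butanamide F10.
  - Single addition of LiCHBr2 should give, after work-up, (4R)-1,1-dibromo-5-(tert-butyldimethylsilyloxy)-4-ArT-pentan-2-one F11.
  - LiN(SiMe3)2 converts F11 into enolate 16, from which n-BuLi and TIPSCl lead to 18 as in step 7.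

**Step 12.**
- Risk: intermolecular O-alkylation of the two bystander phenols and alkylation of the reduced azodicarboxylate competing with ring closure.
- Fallback (from 28, back at 31, replacing steps 11 and 12): fluoride-triggered Williamson closure.
  - HF·pyridine/pyridine should remove only the primary alkyl silyl ether of 28 and give 4-[(2R)-3-hydroxy-2-ArT-propyl]-3-methoxy-2-(3-methylbut-2-en-1-yl)-5-(triisopropylsilyloxy)phenol F12.
  - Appel bromination (PPh3, CBr4) should give 4-[(2R)-3-bromo-2-ArT-propyl]-3-methoxy-2-(3-methylbut-2-en-1-yl)-5-(triisopropylsilyloxy)phenol F13.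
  - Bu4NF in dilute THF then unmasks the C8a phenoxide next to the leaving group, so intramolecular Williamson etherification accompanies desilylation and gives 31 in the same operation.

## Further compounds

F1 | step 10 | 3-hydroxy-2-[(2R)-3-hydroxy-2-[2,2-dimethyl-5-(triisopropylsilyloxy)-2H-chromen-8-yl]propyl]cyclobut-2-en-1-one | O=C1CC(O)=C1C[C@H](c1ccc(O[Si](C(C)C)(C(C)C)C(C)C)c2c1OC(C)(C)C=C2)CO
F2 | step 10 | (4R)-4-[2,2-dimethyl-5-(triisopropylsilyloxy)-2H-chromen-8-yl]-2-oxabicyclo[4.2.0]oct-1(6)-en-7-one | O=C1CC2=C1C[C@H](c1ccc(O[Si](C(C)C)(C(C)C)C(C)C)c3c1OC(C)(C)C=C3)CO2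
F3 | step 10 | (3R)-3-[2,2-dimethyl-5-(triisopropylsilyloxy)-2H-chromen-8-yl]-5-methoxy-6-(3-methylbut-2-en-1-yl)-3,4-dihydro-2H-chromen-7-ol | COc1c(CC=C(C)C)c(O)cc2c1C[C@H](c1ccc(O[Si](C(C)C)(C(C)C)C(C)C)c3c1OC(C)(C)C=C3)CO2
F4 | step 7 | (4R)-4-[2,2-dimethyl-5-(triisopropylsilyloxy)-2H-chromen-8-yl]tetrahydrofuran-2-ol | OC1C[C@H](c2ccc(O[Si](C(C)C)(C(C)C)C(C)C)c3c2OC(C)(C)C=C3)CO1
F5 | step 7 | (2R)-2-[2,2-dimethyl-5-(triisopropylsilyloxy)-2H-chromen-8-yl]pent-4-yn-1-ol | C#CC[C@H](c1ccc(O[Si](C(C)C)(C(C)C)C(C)C)c2c1OC(C)(C)C=C2)CO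
F6 | step 7 | tert-butyldimethyl{[(2R)-2-[2,2-dimethyl-5-(triisopropylsilyloxy)-2H-chromen-8-yl]pent-4-yn-1-yl]oxy}silane | C#CC[C@H](c1ccc(O[Si](C(C)C)(C(C)C)C(C)C)c2c1OC(C)(C)C=C2)CO[Si](C)(C)C(C)(C)C
F7 | step 5 | (4S)-3-[(2E)-4-(tert-butyldimethylsilyloxy)but-2-enoyl]-4-phenyl-1,3-oxazolidin-2-one | O=C1OC[C@H](c2ccccc2)N1C(=O)/C=C/CO[Si](C)(C)C(C)(C)C
F8 | step 5 | (4S)-3-[(3R)-4-(tert-butyldimethylsilyloxy)-3-[2,2-dimethyl-5-(triisopropylsilyloxy)-2H-chromen-8-yl]butanoyl]-4-phenyl-1,3-oxazolidin-2-one | O=C1OC[C@H](c2ccccc2)N1C(=O)C[C@H](c1ccc(O[Si](C(C)C)(C(C)C)C(C)C)c2c1OC(C)(C)C=C2)CO[Si](C)(C)C(C)(C)C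
F9 | step 6 | (3R)-4-hydroxy-N-methoxy-N-methyl-3-[2,2-dimethyl-5-(triisopropylsilyloxy)-2H-chromen-8-yl]butanamide | CON(C)C(=O)C[C@H](c1ccc(O[Si](C(C)C)(C(C)C)C(C)C)c2c1OC(C)(C)C=C2)CO
F10 | step 6 | (3R)-4-(tert-butyldimethylsilyloxy)-N-methoxy-N-methyl-3-[2,2-dimethyl-5-(triisopropylsilyloxy)-2H-chromen-8-yl]butanamide | CON(C)C(=O)C[C@H](c1ccc(O[Si](C(C)C)(C(C)C)C(C)C)c2c1OC(C)(C)C=C2)CO[Si](C)(C)C(C)(C)C
F11 | step 6 | (4R)-1,1-dibromo-5-(tert-butyldimethylsilyloxy)-4-[2,2-dimethyl-5-(triisopropylsilyloxy)-2H-chromen-8-yl]pentan-2-one | BrC(Br)C(=O)C[C@H](c1ccc(O[Si](C(C)C)(C(C)C)C(C)C)c2c1OC(C)(C)C=C2)CO[Si](C)(C)C(C)(C)C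
F12 | step 12 | 4-[(2R)-3-hydroxy-2-[2,2-dimethyl-5-(triisopropylsilyloxy)-2H-chromen-8-yl]propyl]-3-methoxy-2-(3-methylbut-2-en-1-yl)-5-(triisopropylsilyloxy)phenol | COc1c(CC=C(C)C)c(O)cc(O[Si](C(C)C)(C(C)C)C(C)C)c1C[C@H](c1ccc(O[Si](C(C)C)(C(C)C)C(C)C)c2c1OC(C)(C)C=C2)CO
F13 | step 12 | 4-[(2R)-3-bromo-2-[2,2-dimethyl-5-(triisopropylsilyloxy)-2H-chromen-8-yl]propyl]-3-methoxy-2-(3-methylbut-2-en-1-yl)-5-(triisopropylsilyloxy)phenol | COc1c(CC=C(C)C)c(O)cc(O[Si](C(C)C)(C(C)C)C(C)C)c1C[C@H](c1ccc(O[Si](C(C)C)(C(C)C)C(C)C)c2c1OC(C)(C)C=C2)CBr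
A1 | alternative 1 | (3R)-5-hydroxy-7-(methoxymethoxy)-3-[5-(methoxymethoxy)-2,2-dimethyl-2H-chromen-8-yl]chroman-2-one | COCOc1cc(O)c2C[C@H](c3ccc(OCOC)c4c3OC(C)(C)C=C4)C(=O)Oc2c1
A2 | alternative 1 | 5-(methoxymethoxy)-2-[(phenylsulfonyl)methyl]benzene-1,3-diol | COCOc1cc(O)c(CS(=O)(=O)c2ccccc2)c(O)c1
A3 | alternative 1 | 5-hydroxy-3-(methoxymethoxy)-6-methylidenecyclohexa-2,4-dien-1-one | C=C1C(=O)C=C(OCOC)C=C1O
A4 | alternative 1 | 2-[5-(methoxymethoxy)-2,2-dimethyl-2H-chromen-8-yl]acetic acid | OC(=O)Cc1ccc(OCOC)c2c1OC(C)(C)C=C2
A5 | alternative 2 | 2-{(1R)-1-[5-(methoxymethoxy)-2,2-dimethyl-2H-chromen-8-yl]-2-[2-methoxy-4,6-bis(methoxymethoxy)-3-(3-methylbut-2-en-1-yl)phenyl]ethyl}-4,4,5,5-tetramethyl-1,3,2-dioxaborolane | COc1c(CC=C(C)C)c(OCOC)cc(OCOC)c1C[C@H](c1ccc(OCOC)c2c1OC(C)(C)C=C2)B1OC(C)(C)C(C)(C)O1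
A6 | alternative 2 | 2-methoxy-4,6-bis(methoxymethoxy)-3-(3-methylbut-2-en-1-yl)phenyl trifluoromethanesulfonate | COc1c(CC=C(C)C)c(OCOC)cc(OCOC)c1OS(=O)(=O)C(F)(F)F
A7 | alternative 2 | [5-(methoxymethoxy)-2,2-dimethyl-2H-chromen-8-yl]lithium | [Li]c1ccc(OCOC)c2c1OC(C)(C)C=C2
A8 | alternative 2 | 4,4,5,5-tetramethyl-2-vinyl-1,3,2-dioxaborolane | C=CB1OC(C)(C)C(C)(C)O1
A9 | alternative 3 | (3R)-5-methoxy-7-(methoxymethoxy)-3-[5-(methoxymethoxy)-2,2-dimethyl-2H-chromen-8-yl]-6-(3-methylbut-2-en-1-yl)-3,4-dihydro-2H-chromene | COc1c(CC=C(C)C)c(OCOC)cc2c1C[C@H](c1ccc(OCOC)c3c1OC(C)(C)C=C3)CO2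
A10 | alternative 3 | (3R)-5-methoxy-7-(methoxymethoxy)-3-[4-(methoxymethoxy)-2-(2-methylbut-3-yn-2-yloxy)phenyl]-6-(3-methylbut-2-en-1-yl)-3,4-dihydro-2H-chromene | COc1c(CC=C(C)C)c(OCOC)cc2c1C[C@H](c1ccc(OCOC)cc1OC(C)(C)C#C)CO2
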